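**Retrosynthetic overview**

1. The route rests on the non-aromatic ring, an enolised cyclohexane-1,3,5-trione. Written as its C3 ethyl / C5 menthyl bis-enol ether it is a 6,6-disubstituted cyclohexa-2,4-dien-1-one: oxygen on C1, C3 and C5, a free CH at C2, the CH2 bridge to the acylresorcinol ring on C4, and the C(Me)(prenyl) stereocentre at C6, which blocks aromatisation.
2. Late stage: the butanoyl group goes onto C2 by O-acylation and O-to-C shift once the C3 enol is unmasked; one final acid treatment frees the C5 enol and both phenols.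
3. Key disconnection: the dienone ring from a 2-(arylmethyl)-3-menthyloxy-4-methyl-4-prenylcyclobutenone and ethoxyacetylene. C1–C2 and C3–C4 come from a ketene/alkyne [2+2]; C1–C6 is re-formed by 6π electrocyclisation.
4. The cyclobutenone comes from methyl(prenyl)ketene and the menthyl ynol ether ArCH2C≡C–OMen by [2+2]. The ynol ether comes from (−)-menthol and trichloroethylene, joined to the benzylic bromide by Negishi coupling. The arene comes from 5-methoxyresorcinol by two directed ortho-lithiations.
5. Ring order: four-membered ring (step 10), then the six-membered dienone ring (step 11); the benzene ring is bought.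

Key step: step 11

Assumption: the target is one tautomer of an enolised β-triketone, so keto/enol positions are treated as mobile and only the quaternary carbon (R in the drawn tautomer) is set and tracked.

Abbreviations: ArCH2 = [3-hexanoyl-4-methoxy-2,6-bis(methoxymethoxy)phenyl]methyl; Men = (1R,2S,5R)-menthyl; prenyl = 3-methylbut-2-en-1-yl. Dienone locants: C1 carbonyl, C2 CH, C3 OEt, C4 CH2Ar, C5 OMen, C6 quaternary.

**Route**

Step 1
Reactants: 1 5-methoxyresorcinol
Product: 2 1-methoxy-3,5-bis(methoxymethoxy)benzene
Conditions: MOMCl, iPr2NEt, CH2Cl2, 0 °C → rt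
Reagents that add atoms: chloromethyl methyl ether, COCCl
Why: Double O-alkylation of the phenols (Williamson-type acetal formation) installs groups that direct both later lithiations and come off in acid.

Step 2
Reactants: 2 1-methoxy-3,5-bis(methoxymethoxy)benzene
Product: 5 [4-methoxy-2,6-bis(methoxymethoxy)phenyl]methanol, via aryllithium 3 (not isolated), via aryl aldehyde 4 (not isolated)
Conditions: n-BuLi, THF, 0 °C; DMF, 0 °C → rt; then MeOH, NaBH4, 0 °C
Reagents that add atoms: N,N-dimethylformamide, CN(C)C=O
Why: Directed ortho-metalation occurs at the carbon flanked by both MOM ethers, the most strongly coordinated site, and formylation followed by NaBH4 reduction in the same flask gives the benzylic alcohol whose carbon becomes the methylene bridge.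

Step 3
Reactants: 6 hexanoyl chloride
Product: 7 N-methoxy-N-methylhexanamide
Conditions: MeNH(OMe)·HCl, Et3N, CH2Cl2, 0 °C → rt
Reagents that add atoms: N,O-dimethylhydroxylamine hydrochloride, CNOC.Cl
Why: Schotten–Baumann-type N-acylation gives the Weinreb amide, which holds the acylation of step 4 at the ketone oxidation level.

Step 4
Reactants: 5 [4-methoxy-2,6-bis(methoxymethoxy)phenyl]methanol; 7 N-methoxy-N-methylhexanamide
Product: 9 1-[3-(hydroxymethyl)-6-methoxy-2,4-bis(methoxymethoxy)phenyl]hexan-1-one, via dilithio intermediate 8 (not isolated)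
Conditions: n-BuLi (2.1 equiv), TMEDA, THF, 0 °C → rt; 7, −78 → 0 °C; aq NH4Cl
Reagents that add atoms: none
Why: The first equivalent of base forms the lithium alkoxide, which protects the benzylic position, the second metalates the only remaining kind of ring position, between OMOM and OMe (directed ortho-metalation), and the aryllithium gives the ketone without over-addition (Weinreb ketone synthesis).

Step 5
Reactants: 9 1-[3-(hydroxymethyl)-6-methoxy-2,4-bis(methoxymethoxy)phenyl]hexan-1-one
Product: 10 1-[3-(bromomethyl)-6-methoxy-2,4-bis(methoxymethoxy)phenyl]hexan-1-one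
Conditions: CBr4, PPh3, 2,6-lutidine, CH2Cl2, 0 °C; short neutral alumina plug, used at once
Reagents that add atoms: carbon tetrabromide, BrC(Br)(Br)Br
Why: The Appel reaction converts the primary benzylic alcohol into the bromide under neutral conditions that leave the MOM ethers and the hindered ketone untouched; the electron-rich bromide is not stored.

Step 6
Reactants: 11 (−)-menthol; 12 trichloroethylene
Product: 15 (1R,2S,5R)-menthyl (E)-1,2-dichlorovinyl ether, via potassium menthoxide 13 (not isolated), via dichloroacetylene 14 (not isolated)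
Conditions: KH (2.2 equiv), THF, rt; Cl2C=CHCl, −50 °C → rt
Reagents that add atoms: none
Why: The potassium alkoxide adds to dichloroacetylene formed in situ from trichloroethylene (net vinylic substitution), the established entry to 1,2-dichlorovinyl ethers of secondary alcohols, and the menthyl stereocentres are not touched.

Step 7
Reactants: 15 (1R,2S,5R)-menthyl (E)-1,2-dichlorovinyl ether; 10 1-[3-(bromomethyl)-6-methoxy-2,4-bis(methoxymethoxy)phenyl]hexan-1-one
Product: 19 ArCH2–C≡C–OMen (menthyl 3-arylprop-1-ynyl ether), via chloroalkynyl ether 16 (not isolated), via lithium acetylide 17 (not isolated), via alkynylzinc chloride 18 (not isolated)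
Conditions: n-BuLi (2.1 equiv), THF, −78 → −40 °C; ZnCl2, −40 → 0 °C; 10, Pd(PPh3)4 (5 mol %), 0 °C → rt; Et3N-washed silica
Reagents that add atoms: none
Why: Elimination and chlorine–lithium exchange give the lithium alkoxyacetylide, and transmetalation to zinc followed by Negishi coupling at zerovalent palladium forms the C(sp)–C(sp3) bond without exposing the enolisable aryl ketone to a basic lithium acetylide.

Step 8
Reactants: 20 propionic acid; 21 prenyl bromide
Product: 23 2,5-dimethylhex-4-enoic acid (racemic), via dilithium enediolate 22 (not isolated)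
Conditions: LiN(iPr)2 (2.1 equiv, commercial solution), THF, 0 °C; prenyl bromide, 0 °C → rt; aq HCl
Reagents that add atoms: none
Why: Alkylation of the carboxylic acid dianion with the primary allylic bromide at its unsubstituted terminus gives the acid, whose stereocentre disappears in the ketene.

Step 9
Reactants: 23 2,5-dimethylhex-4-enoic acid
Product: 24 2,5-dimethylhex-4-enoyl chloride
Conditions: (COCl)2, DMF (cat.), CH2Cl2, 0 °C → rt; concentrate
Reagents that add atoms: oxalyl chloride, O=C(Cl)C(=O)Cl
Why: Standard acid chloride formation through the Vilsmeier-type chloroiminium catalyst, which the trisubstituted alkene tolerates at low temperature.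

Step 10
Reactants: 19 ArCH2–C≡C–OMen; 24 2,5-dimethylhex-4-enoyl chloride
Product: 26 2-(ArCH2)-3-(menthyloxy)-4-methyl-4-prenylcyclobut-2-en-1-one (both C4 epimers), via methyl(prenyl)ketene 25 (not isolated)
Conditions: Et3N, MeCN, 35 °C, slow addition of 24 (2 equiv)
Reagents that add atoms: none
Why: Dehydrochlorination gives the ketoketene, whose central carbon is attacked by the nucleophilic CH2Ar-bearing carbon of the ynol ether in a regioselective ketene–alkoxyalkyne [2+2] cycloaddition, which puts C=O next to the arylmethyl carbon and the quaternary carbon next to C–OMen; the new C4 centre forms as both epimers, which is harmless because it is planarised in step 11.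

Step 11
Reactants: 26 2-(ArCH2)-3-(menthyloxy)-4-methyl-4-prenylcyclobut-2-en-1-one; 27 ethoxyacetylene
Product: 31 (6R)-4-(ArCH2)-3-ethoxy-5-(menthyloxy)-6-methyl-6-prenylcyclohexa-2,4-dien-1-one, via vinylketene 28 (not isolated), via vinylcyclobutenone 29 (not isolated), via dienylketene 30 (not isolated)
Conditions: ethoxyacetylene (10 equiv, solution in hexanes), toluene, 80–90 °C, sealed tube; separation of the C6 epimers on silica, then preparative HPLC
Reagents that add atoms: none
Why: Proposed new method: heating opens either C4 epimer of 26 by conrotatory 4π ring opening to vinylketene 28, the nucleophilic CH carbon of ethoxyacetylene adds to the ketene carbon in a regioselective [2+2] to give 29, a second 4π opening gives dienylketene 30, and thermal disrotatory 6π electrocyclisation closes the six-membered ring through the C1–C6 bond (C1–C2 and C3–C4 come from the [2+2]). The closest known reaction type is the Danheiser benzannulation of cyclobutenones with alkoxyalkynes, which normally ends in a resorcinol monoether, whereas here C6 is quaternary, so the sequence stops at the cyclohexa-2,4-dienone and has to set a stereocentre. C6 is created in the 6π closure, and its configuration follows from the face of the enol ether terminus taken by the ketene carbon, that is from the helical sense of the closing triene combined with the geometry of the C5=C6 double bond; the (1R,2S,5R)-menthyloxy group on the neighbouring C5 makes the competing closures diastereomeric and is the only controlling element. Because methyl and prenyl differ little, only a modest facial bias can be claimed, and what the substrate guarantees is that the two C6 epimers are diastereomers, so the (6R) epimer 31 is isolated by chromatography and its configuration is to be assigned by X-ray or ECD. The step also needs chemoselectivity, capture of 28 by the alkyne before intramolecular [2+2] of the ketene with the prenyl double bond, and this is secured by the excess of the far more nucleophilic ynol ether and by the fully substituted ketene α-carbon, which would have to bond to the CMe2 carbon.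

Step 12
Reactants: 31 (6R)-4-(ArCH2)-3-ethoxy-5-(menthyloxy)-6-methyl-6-prenylcyclohexa-2,4-dien-1-one
Product: 32 (6R)-4-(ArCH2)-3-hydroxy-5-(menthyloxy)-6-methyl-6-prenylcyclohexa-2,4-dien-1-one
Conditions: LiOH·H2O, THF/H2O, 40 °C; then 0.5 M HCl to pH 4, 0 °C
Reagents that add atoms: lithium hydroxide (aqueous), [Li+].[OH-]
Why: Hydroxide adds to C3, the less hindered β-carbon of the vinylogous ester, and expels ethoxide (addition–elimination, vinylogous saponification), after which the enolate is inert to further attack, so the hindered menthyl enol ether, the MOM ethers and C6 are untouched.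

Step 13
Reactants: 32 (6R)-4-(ArCH2)-3-hydroxy-5-(menthyloxy)-6-methyl-6-prenylcyclohexa-2,4-dien-1-one; 33 butanoyl chloride
Product: 35 2-(ArCH2)-6-butanoyl-5-hydroxy-3-(menthyloxy)-4-methyl-4-prenylcyclohexa-2,5-dien-1-one (quaternary carbon as in 31; formally 4S in this tautomer numbering), via enol butyrate 34 (not isolated)
Conditions: n-PrCOCl, Et3N, CH2Cl2, 0 °C; then DMAP (0.3 equiv), rt
Reagents that add atoms: none
Why: O-acylation of the cyclic 1,3-dicarbonyl enol followed by DMAP-catalysed O-to-C acyl migration delivers the butanoyl group to the only free carbon between two carbonyls (C2 of 32) and gives the chelated 2-acyl-1,3-dione without affecting the quaternary carbon.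

Step 14
Reactants: 35 2-(ArCH2)-6-butanoyl-5-hydroxy-3-(menthyloxy)-4-methyl-4-prenylcyclohexa-2,5-dien-1-one
Product: 36 (4R)-6-butanoyl-2-[(3-hexanoyl-2,6-dihydroxy-4-methoxyphenyl)methyl]-3,5-dihydroxy-4-methyl-4-(3-methylbut-2-enyl)cyclohexa-2,5-dien-1-one (CNP0219201.1)
Conditions: 2 M HCl (aq), THF, 45 °C
Reagents that add atoms: water, O
Why: Aqueous acid hydrolyses the remaining vinylogous ester by addition of water at the menthyloxy-bearing carbon with loss of menthol and cleaves both aryl MOM acetals, while the aryl methyl ether, the ketones and, at this temperature, the prenyl group should persist and the quaternary carbon cannot epimerise.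

**Compound list**

1 | 5-methoxyresorcinol | COc1cc(O)cc(O)c1 | starting material
2 | 1-methoxy-3,5-bis(methoxymethoxy)benzene | COCOc1cc(OC)cc(OCOC)c1 | intermediate
3 | [4-methoxy-2,6-bis(methoxymethoxy)phenyl]lithium | COCOc1cc(OC)cc(OCOC)c1[Li] | intermediate
4 | 4-methoxy-2,6-bis(methoxymethoxy)benzaldehyde | COCOc1cc(OC)cc(OCOC)c1C=O | intermediate
5 | [4-methoxy-2,6-bis(methoxymethoxy)phenyl]methanol | COCOc1cc(OC)cc(OCOC)c1CO | intermediate
6 | hexanoyl chloride | CCCCCC(=O)Cl | starting material
7 | N-methoxy-N-methylhexanamide | CCCCCC(=O)N(C)OC | intermediate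
8 | dilithio intermediate (lithium benzylic alkoxide, ring lithium between OMOM and OMe) | [Li]OCc1c(OCOC)cc(OC)c([Li])c1OCOC | intermediate
9 | 1-[3-(hydroxymethyl)-6-methoxy-2,4-bis(methoxymethoxy)phenyl]hexan-1-one | CCCCCC(=O)c1c(OC)cc(OCOC)c(CO)c1OCOC | intermediate
10 | 1-[3-(bromomethyl)-6-methoxy-2,4-bis(methoxymethoxy)phenyl]hexan-1-one | CCCCCC(=O)c1c(OC)cc(OCOC)c(CBr)c1OCOC | intermediate
11 | (−)-menthol, (1R,2S,5R) | CC(C)[C@@H]1CC[C@@H](C)C[C@H]1O | starting material
12 | trichloroethylene | ClC=C(Cl)Cl | starting material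
13 | potassium (1R,2S,5R)-menthoxide | CC(C)[C@@H]1CC[C@@H](C)C[C@H]1[O-].[K+] | intermediate
14 | dichloroacetylene | ClC#CCl | intermediate
15 | (1R,2S,5R)-menthyl (E)-1,2-dichlorovinyl ether | CC(C)[C@@H]1CC[C@@H](C)C[C@H]1O/C(Cl)=C\Cl | intermediate
16 | chloroethynyl (1R,2S,5R)-menthyl ether | CC(C)[C@@H]1CC[C@@H](C)C[C@H]1OC#CCl | intermediate
17 | lithium (menthyloxy)acetylide | CC(C)[C@@H]1CC[C@@H](C)C[C@H]1OC#C[Li] | intermediate
18 | [(menthyloxy)ethynyl]zinc chloride | CC(C)[C@@H]1CC[C@@H](C)C[C@H]1OC#C[Zn]Cl | intermediate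
19 | 1-[6-methoxy-2,4-bis(methoxymethoxy)-3-[3-(menthyloxy)prop-2-ynyl]phenyl]hexan-1-one | CC(C)[C@@H]1CC[C@@H](C)C[C@H]1OC#CCc1c(OCOC)cc(OC)c(C(=O)CCCCC)c1OCOC | intermediate
20 | propionic acid | CCC(=O)O | starting material
21 | prenyl bromide | CC(C)=CCBr | starting material
22 | dilithium enediolate of propionic acid | CC=C(O[Li])O[Li] | intermediate
23 | 2,5-dimethylhex-4-enoic acid (racemic) | CC(CC=C(C)C)C(=O)O | intermediate
24 | 2,5-dimethylhex-4-enoyl chloride (racemic) | CC(CC=C(C)C)C(=O)Cl | intermediate
25 | methyl(prenyl)ketene | CC(CC=C(C)C)=C=O | intermediate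
26 | 2-(ArCH2)-3-(menthyloxy)-4-methyl-4-prenylcyclobut-2-en-1-one, both C4 epimers | CC(C)[C@@H]1CC[C@@H](C)C[C@H]1OC1=C(Cc2c(OCOC)cc(OC)c(C(=O)CCCCC)c2OCOC)C(=O)C1(C)CC=C(C)C | intermediate
27 | ethoxyacetylene | CCOC#C | starting material
28 | vinylketene, 2-(ArCH2)-3-(menthyloxy)-4,7-dimethylocta-1,3,6-trien-1-one, both enol ether geometries | CC(C)[C@@H]1CC[C@@H](C)C[C@H]1OC(=C(C)CC=C(C)C)C(Cc2c(OCOC)cc(OC)c(C(=O)CCCCC)c2OCOC)=C=O | intermediate
29 | 4-(ArCH2)-3-ethoxy-4-[1-(menthyloxy)-2,5-dimethylhexa-1,4-dienyl]cyclobut-2-en-1-one, mixture of isomers | CC(C)[C@@H]1CC[C@@H](C)C[C@H]1OC(=C(C)CC=C(C)C)C1(Cc2c(OCOC)cc(OC)c(C(=O)CCCCC)c2OCOC)C(=O)C=C1OCC | intermediate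
30 | dienylketene, 4-(ArCH2)-3-ethoxy-5-(menthyloxy)-6,9-dimethyldeca-1,3,5,8-tetraen-1-one | CC(C)[C@@H]1CC[C@@H](C)C[C@H]1OC(=C(C)CC=C(C)C)C(Cc2c(OCOC)cc(OC)c(C(=O)CCCCC)c2OCOC)=C(OCC)C=C=O | intermediate
31 | (6R)-4-(ArCH2)-3-ethoxy-5-(menthyloxy)-6-methyl-6-prenylcyclohexa-2,4-dien-1-one | CC(C)[C@@H]1CC[C@@H](C)C[C@H]1OC1=C(Cc2c(OCOC)cc(OC)c(C(=O)CCCCC)c2OCOC)C(OCC)=CC(=O)[C@]1(C)CC=C(C)C | intermediate
32 | (6R)-4-(ArCH2)-3-hydroxy-5-(menthyloxy)-6-methyl-6-prenylcyclohexa-2,4-dien-1-one | CC(C)[C@@H]1CC[C@@H](C)C[C@H]1OC1=C(Cc2c(OCOC)cc(OC)c(C(=O)CCCCC)c2OCOC)C(O)=CC(=O)[C@]1(C)CC=C(C)C | intermediate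
33 | butanoyl chloride | CCCC(=O)Cl | starting material
34 | enol butyrate, (6R)-4-(ArCH2)-3-(butanoyloxy)-5-(menthyloxy)-6-methyl-6-prenylcyclohexa-2,4-dien-1-one | CC(C)[C@@H]1CC[C@@H](C)C[C@H]1OC1=C(Cc2c(OCOC)cc(OC)c(C(=O)CCCCC)c2OCOC)C(OC(=O)CCC)=CC(=O)[C@]1(C)CC=C(C)C | intermediate
35 | 2-(ArCH2)-6-butanoyl-5-hydroxy-3-(menthyloxy)-4-methyl-4-prenylcyclohexa-2,5-dien-1-one, quaternary carbon as in 31 | CC(C)[C@@H]1CC[C@@H](C)C[C@H]1OC1=C(Cc2c(OCOC)cc(OC)c(C(=O)CCCCC)c2OCOC)C(=O)C(C(=O)CCC)=C(O)[C@]1(C)CC=C(C)C | intermediate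
36 | (4R)-6-butanoyl-2-[(3-hexanoyl-2,6-dihydroxy-4-methoxyphenyl)methyl]-3,5-dihydroxy-4-methyl-4-(3-methylbut-2-enyl)cyclohexa-2,5-dien-1-one | CCCCCC(=O)c1c(OC)cc(O)c(CC2=C(O)[C@@](C)(CC=C(C)C)C(O)=C(C(=O)CCC)C2=O)c1O | target

**Step count**

Total: 14 steps.
Longest linear sequence: 10 steps (1, 2, 4, 5, 7, 10, 11, 12, 13, 14).

**Steps most likely to fail**

1. Step 11 (proposed new method). Three processes threaten it. Facial selection in the 6π closure may be poor, because both enol ether geometries form and the menthyl group only weakly biases the helical sense. The vinylketene may be diverted by intramolecular [2+2] onto the prenyl double bond. Ethoxyacetylene may be lost by retro-ene fragmentation at the temperature the ring opening needs.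
Fallback, known chemistry, setting out from bromide 10 and returning at target 36: purchased 2-methylphloroglucinol (Cc1c(O)cc(O)cc1O) is C-acylated with butanoyl chloride 33 (AlCl3, Friedel–Crafts) to 1-(2,4,6-trihydroxy-3-methylphenyl)butan-1-one F1. Base-mediated alkylative dearomatisation with prenyl bromide 21 (NaOMe, MeOH, 0 °C) at the methyl-bearing carbon gives racemic 2-butanoyl-3,5-dihydroxy-4-methyl-4-prenylcyclohexa-2,5-dien-1-one F2, separated from the ring-prenylated aromatic isomer. HPLC on a chiral stationary phase delivers the (4R)-enantiomer F3. C-benzylation of F3 at its remaining ring CH with 10 (NaOMe, MeOH) gives the bis-MOM ether of the target F4, and mild methanolysis (HCl, MeOH, rt) returns to 36.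

2. Step 10. Dehydrochlorination to the ketoketene may be slow, the ketene may dimerise, and the secondary-alkyl ynol ether may fragment thermally before it is captured.
Fallback, setting out from acid chloride 24 and ynol ether 19 and returning at cyclobutenone 26: 24 is converted with dimethylamine into N,N,2,5-tetramethylhex-4-enamide F5. Tf2O and 2,4,6-collidine in CH2Cl2 generate the non-dimerising keteniminium triflate F6, which undergoes [2+2] cycloaddition with 19 to the cyclobutenyliminium triflate F7. Aqueous NaHCO3 hydrolyses F7 to 26.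

3. Step 14. Acid may cyclise the prenyl group onto a neighbouring enol oxygen before the hindered menthyl enol ether has hydrolysed, or the hydrolysis may stop short.
Fallback, setting out from 35 and returning at 36: TsOH (cat.) in dry MeOH at 40 °C removes both MOM groups and exchanges the menthyloxy for a methoxy group, giving the methyl enol ether of the target F8 under much milder acid. The methyl group is then removed by SN2 dealkylation (LiCl, DMF, 90 °C), which needs no acid, to give 36.

**Further compounds**

F1 | step 11 | 1-(2,4,6-trihydroxy-3-methylphenyl)butan-1-one | CCCC(=O)c1c(O)cc(O)c(C)c1O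
F2 | step 11 | racemic 2-butanoyl-3,5-dihydroxy-4-methyl-4-(3-methylbut-2-enyl)cyclohexa-2,5-dien-1-one | CCCC(=O)C1=C(O)C(C)(CC=C(C)C)C(O)=CC1=O
F3 | step 11 | (4R)-2-butanoyl-3,5-dihydroxy-4-methyl-4-(3-methylbut-2-enyl)cyclohexa-2,5-dien-1-one | CCCC(=O)C1=C(O)[C@](C)(CC=C(C)C)C(O)=CC1=O
F4 | step 11 | bis(methoxymethyl) ether of 36 | CCCCCC(=O)c1c(OC)cc(OCOC)c(CC2=C(O)[C@@](C)(CC=C(C)C)C(O)=C(C(=O)CCC)C2=O)c1OCOC
F5 | step 10 | N,N,2,5-tetramethylhex-4-enamide | CC(CC=C(C)C)C(=O)N(C)C
F6 | step 10 | N,N-dimethyl keteniminium triflate of methyl(prenyl)ketene | CC(CC=C(C)C)=C=[N+](C)C.[O-]S(=O)(=O)C(F)(F)F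
F7 | step 10 | N,N-dimethyliminium triflate of cyclobutenone 26 | CC(C)[C@@H]1CC[C@@H](C)C[C@H]1OC1=C(Cc2c(OCOC)cc(OC)c(C(=O)CCCCC)c2OCOC)C(=[N+](C)C)C1(C)CC=C(C)C.[O-]S(=O)(=O)C(F)(F)F
F8 | step 14 | methyl enol ether of 36 at the former menthyloxy carbon | CCCCCC(=O)c1c(OC)cc(O)c(CC2=C(OC)[C@@](C)(CC=C(C)C)C(O)=C(C(=O)CCC)C2=O)c1O
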